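## Retrosynthetic overview

1. Target 25 ⇒ aromatic chromanone acid 23 + prenyl acetate: ring A is dearomatised in the last step by a ligand-controlled Tsuji–Trost C-prenylation of the unprotected substrate (sets the quaternary C6).
2. 23 ⇒ sulfone 14 + aldehyde 19: the C11 chain is grown on the ring by enamine-catalysed alkylation of an ortho-quinone methide (sets the side-chain CH), then an isopropylidene Wittig.
3. 14 ⇒ 6-formylchromanone 8 + cinnamaldehyde: iminium-catalysed Michael addition/hemiacetalisation at C8 (sets the benzylic CH).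
4. 8 ⇒ 2,4,6-trihydroxybenzaldehyde + a chiral-pool hydroxy ester: the formyl group steers the Mitsunobu to 4-OH (fixing C6 versus C8) and later becomes the side-chain CH2.
5. Ring order: benzene ring A bought; pyranone ring B closed in steps 2–3; transient lactol/lactone rings in steps 4–8; ring A dearomatised in step 10. No protecting groups.

Assumption: 25 is one enol tautomer of a 2-acylcyclohexane-1,3,5-trione and the product of step 10 is this tautomeric system; the ligand enantiomer that gives 6S in step 10 must be chosen by experiment.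

## Route

Step 1
Reactants: 1 tert-butyl (3S)-3-hydroxybutanoate
Product: 3 tert-butyl (2S,3S)-3-hydroxy-2-methylbutanoate, via dilithium alkoxide enolate 2 (not isolated)
Conditions: LiN(i-Pr)2 (2.2 equiv), THF, −78 → −20 °C; MeI, −78 → 0 °C; H2O
Reagents that add atoms: iodomethane, CI
Why: Fráter–Seebach alkylation, in which the chelated dilithium alkoxide enolate is methylated anti to the C3 oxygen (about 95:5) while the (3S) carbinol carbon from the chiral pool is untouched.

Step 2
Reactants: 3 tert-butyl (2S,3S)-3-hydroxy-2-methylbutanoate; 4 2,4,6-trihydroxybenzaldehyde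
Product: 5 tert-butyl (2S,3R)-3-(4-formyl-3,5-dihydroxyphenoxy)-2-methylbutanoate
Conditions: PPh3, DIAD, THF, 0 → 25 °C (1.3 equiv of 4)
Reagents that add atoms: none
Why: Mitsunobu reaction in which the 4-OH of 4 (para to CHO, most acidic, least hindered; the 2- and 6-OH are tied up by the formyl group) is the nucleophile, and SN2 inversion turns the (3S) carbinol into the (3R) aryl ether that becomes C2 of ring B.

Step 3
Reactants: 5 tert-butyl (2S,3R)-3-(4-formyl-3,5-dihydroxyphenoxy)-2-methylbutanoate
Product: 8 (2R,3R)-5,7-dihydroxy-2,3-dimethyl-4-oxochromane-6-carbaldehyde, via carboxylic acid 6 (not isolated), via cis-chromanone 7 (not isolated)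
Conditions: CF3CO2H–CH2Cl2 (1:1), 25 °C; evaporate; CF3SO3H, 0 → 25 °C, 6 h; ice-water
Reagents that add atoms: none
Why: Acidolysis of the tert-butyl ester and intramolecular Friedel–Crafts acylation ortho to the ether oxygen (the two ortho positions are equivalent, so CHO ends up at C6, para to the ring oxygen) close ring B with C2 (R) intact, and acid-mediated enolisation epimerises C3 of the first-formed cis ketone to the more stable trans (2R,3R) isomer (about 4:1 expected; residual 7 is separated and resubmitted).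

Step 4
Reactants: 8 (2R,3R)-5,7-dihydroxy-2,3-dimethyl-4-oxochromane-6-carbaldehyde; 9 (E)-cinnamaldehyde
Product: 10 lactol (2R,3R,10R)-5,8-dihydroxy-2,3-dimethyl-4-oxo-10-phenyl-3,4,9,10-tetrahydro-2H,8H-pyrano[2,3-f]chromene-6-carbaldehyde (7-O hemiacetal; anomers)
Conditions: (R)-2-[diphenyl(trimethylsilyloxy)methyl]pyrrolidine (20 mol%), PhCO2H (20 mol%), CH2Cl2–MeCN, 0 → 25 °C
Reagents that add atoms: none
Why: Iminium-catalysed Michael addition/hemiacetalisation of a vinylogous acid (Hayashi–Jørgensen catalysis), in which C8, the only free ring carbon, attacks the β-carbon of the activated enal on the face left open by the diphenyl(silyloxy)methyl group of the (R)-catalyst to give the (R) benzylic centre, and ring closure with 7-OH makes the addition irreversible.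

Step 5
Reactants: 10 lactol
Product: 11 lactone (2R,3R,10R)-5-hydroxy-2,3-dimethyl-4,8-dioxo-10-phenyl-3,4,9,10-tetrahydro-2H,8H-pyrano[2,3-f]chromene-6-carbaldehyde
Conditions: Dess–Martin periodinane (1.3 equiv), CH2Cl2, 0 → 25 °C
Reagents that add atoms: none
Why: Dess–Martin oxidation of a lactol to the lactone, in which the doubly chelated 5-OH and the aryl aldehyde do not react and no stereocentre is involved.

Step 6
Reactants: 11 lactone
Product: 14 (3R)-3-[(2R,3R)-5,7-dihydroxy-2,3-dimethyl-6-[(4-methylphenyl)sulfonylmethyl]-4-oxochroman-8-yl]-3-phenylpropanoic acid, via hydroxy acid aldehyde 12 (not isolated), via benzylic alcohol 13 (not isolated)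
Conditions: NaOH (4 equiv), THF–H2O, 0 °C; NaBH4, 0 → 20 °C; then AcOH to pH 4, sodium 4-methylbenzenesulfinate (3 equiv), 25 °C
Reagents that add atoms: water, O; sodium 4-methylbenzenesulfinate, [Na+].[O-]S(=O)c1ccc(C)cc1
Why: Saponification of the aryl lactone, chemoselective NaBH4 reduction of the aryl aldehyde (the chelated chromanone carbonyl of the phenoxide and the carboxylate are inert) and acid-promoted SN1-type displacement of the electron-rich ortho-hydroxybenzylic hydroxyl by sulfinate give a bench-stable quinone methide precursor without touching a stereocentre.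

Step 7
Reactants: 15 2-(2-bromoethyl)-1,3-dioxolane; 16 3-chloro-2-methylprop-1-ene
Product: 19 5-methylhex-5-enal, via Grignard reagent 17 (not isolated), via dioxolane acetal 18 (not isolated)
Conditions: Mg, THF, 25 °C; Li2CuCl4 (3 mol%), 16, −10 → 25 °C; then 2 M HCl, THF, 25 °C
Reagents that add atoms: water, O
Why: Kochi-type copper-catalysed coupling of a Grignard reagent with an allylic chloride, then mild acid hydrolysis of the dioxolane; no stereocentre is formed.

Step 8
Reactants: 14 sulfone acid; 19 5-methylhex-5-enal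
Product: 21 lactol acid (3R)-3-[(2R,3R,7R)-5,8-dihydroxy-2,3-dimethyl-7-(3-methylbut-3-en-1-yl)-4-oxo-3,4,7,8-tetrahydro-2H,6H-pyrano[3,2-g]chromen-10-yl]-3-phenylpropanoic acid (7-O hemiacetal of 22; anomers), via ortho-quinone methide 20 (not isolated)
Conditions: (S)-2-[diphenyl(trimethylsilyloxy)methyl]pyrrolidine (20 mol%), Et3N (4 equiv), 19 (3 equiv), CH2Cl2, 0 → 25 °C; dilute HCl work-up
Reagents that add atoms: none
Why: Proposed new method: Et3N-induced 1,4-elimination of sulfinate from the 7-phenoxide of 14 unmasks ortho-quinone methide 20, whose exocyclic CH2 is attacked by the α-carbon of 19 under enamine activation on the face opposite the diphenyl(silyloxy)methyl group of the (S)-catalyst (the facial rule of aldehyde–nitroalkene Michael additions), giving the (R) side-chain centre, which lactol formation then protects from epimerisation; the closest known reactions are aminocatalytic α-alkylations of aldehydes by ortho-quinone methides released from 2-(tosylalkyl)phenols, and because C8 is already substituted the usual methylene-bridged dimerisation of acylphloroglucinols cannot occur.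

Step 9
Reactants: 21 lactol acid
Product: 23 (3R)-3-[(2R,3R)-5,7-dihydroxy-2,3-dimethyl-6-[(2R)-5-methyl-2-(2-methylprop-1-en-1-yl)hex-5-en-1-yl]-4-oxochroman-8-yl]-3-phenylpropanoic acid, via open-chain aldehyde 22 (not isolated)
Conditions: isopropyltriphenylphosphonium iodide (6 equiv), KN(SiMe3)2 (6 equiv), THF, −78 → 0 °C; aq. NH4Cl
Reagents that add atoms: isopropyltriphenylphosphonium iodide, CC(C)[P+](c1ccccc1)(c1ccccc1)c1ccccc1.[I-]
Why: Wittig olefination in which the lactolate opens to aldehyde 22, which the non-stabilised isopropylidene ylide traps at low temperature faster than the α-centre epimerises, while the carboxylate and the phenoxide-deactivated chromanone carbonyl are inert.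

Step 10
Reactants: 23 aromatic chromanone acid; 24 3-methylbut-2-en-1-yl acetate
Product: 25 CNP0155375.5, (3R)-3-[(2R,3R,6S)-4-hydroxy-2,3-dimethyl-6-(3-methylbut-2-en-1-yl)-6-[(2R)-5-methyl-2-(2-methylprop-1-en-1-yl)hex-5-en-1-yl]-5,7-dioxo-3,5,6,7-tetrahydro-2H-chromen-8-yl]-3-phenylpropanoic acid
Conditions: tris(dibenzylideneacetone)dipalladium–chloroform adduct Pd2(dba)3·CHCl3 (2.5 mol%), trans-N,N'-bis[2-(diphenylphosphino)benzoyl]cyclohexane-1,2-diamine (7.5 mol%, enantiomer giving (6S)-25), Et3N (3 equiv), CH2Cl2, 0 → 25 °C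
Reagents that add atoms: none
Why: Proposed new method: Tsuji–Trost dearomative C-prenylation in which zerovalent palladium ionises 24, the ambident phenoxide of 23 attacks the unsubstituted terminus of the prenyl–palladium unit through C6 (C8 is blocked by its secondary benzylic substituent, O-prenylation is reversible under the catalyst and C–C bond formation is the sink) and the chiral pocket of the Trost ligand selects one face of the planar ring to set the quaternary (S) centre; the closest known reactions are palladium-catalysed dearomative allylations of acylphloroglucinols and Trost-ligand-controlled intermolecular allylic dearomatisation of naphthols.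

## Compound list

1 | tert-butyl (3S)-3-hydroxybutanoate | C[C@H](O)CC(=O)OC(C)(C)C | starting material
2 | dilithium alkoxide enolate of 1 | C[C@H](O[Li])C=C(O[Li])OC(C)(C)C | intermediate
3 | tert-butyl (2S,3S)-3-hydroxy-2-methylbutanoate | C[C@H](O)[C@H](C)C(=O)OC(C)(C)C | intermediate
4 | 2,4,6-trihydroxybenzaldehyde | O=Cc1c(O)cc(O)cc1O | starting material
5 | tert-butyl (2S,3R)-3-(4-formyl-3,5-dihydroxyphenoxy)-2-methylbutanoate | C[C@@H](Oc1cc(O)c(C=O)c(O)c1)[C@H](C)C(=O)OC(C)(C)C | intermediate
6 | (2S,3R)-3-(4-formyl-3,5-dihydroxyphenoxy)-2-methylbutanoic acid | C[C@@H](Oc1cc(O)c(C=O)c(O)c1)[C@H](C)C(=O)O | intermediate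
7 | (2R,3S)-5,7-dihydroxy-2,3-dimethyl-4-oxochromane-6-carbaldehyde (cis) | C[C@H]1Oc2cc(O)c(C=O)c(O)c2C(=O)[C@H]1C | intermediate
8 | (2R,3R)-5,7-dihydroxy-2,3-dimethyl-4-oxochromane-6-carbaldehyde (trans) | C[C@H]1Oc2cc(O)c(C=O)c(O)c2C(=O)[C@@H]1C | intermediate
9 | (E)-cinnamaldehyde | O=C/C=C/c1ccccc1 | starting material
10 | lactol (2R,3R,10R)-5,8-dihydroxy-2,3-dimethyl-4-oxo-10-phenyl-3,4,9,10-tetrahydro-2H,8H-pyrano[2,3-f]chromene-6-carbaldehyde (anomers) | C[C@H]1Oc2c3[C@@H](c4ccccc4)CC(O)Oc3c(C=O)c(O)c2C(=O)[C@@H]1C | intermediate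
11 | lactone (2R,3R,10R)-5-hydroxy-2,3-dimethyl-4,8-dioxo-10-phenyl-3,4,9,10-tetrahydro-2H,8H-pyrano[2,3-f]chromene-6-carbaldehyde | C[C@H]1Oc2c3[C@@H](c4ccccc4)CC(=O)Oc3c(C=O)c(O)c2C(=O)[C@@H]1C | intermediate
12 | (3R)-3-[(2R,3R)-6-formyl-5,7-dihydroxy-2,3-dimethyl-4-oxochroman-8-yl]-3-phenylpropanoic acid | C[C@H]1Oc2c([C@@H](c3ccccc3)CC(=O)O)c(O)c(C=O)c(O)c2C(=O)[C@@H]1C | intermediate
13 | (3R)-3-[(2R,3R)-5,7-dihydroxy-6-(hydroxymethyl)-2,3-dimethyl-4-oxochroman-8-yl]-3-phenylpropanoic acid | C[C@H]1Oc2c([C@@H](c3ccccc3)CC(=O)O)c(O)c(CO)c(O)c2C(=O)[C@@H]1C | intermediate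
14 | (3R)-3-[(2R,3R)-5,7-dihydroxy-2,3-dimethyl-6-[(4-methylphenyl)sulfonylmethyl]-4-oxochroman-8-yl]-3-phenylpropanoic acid | C[C@H]1Oc2c([C@@H](c3ccccc3)CC(=O)O)c(O)c(CS(=O)(=O)c3ccc(C)cc3)c(O)c2C(=O)[C@@H]1C | intermediate
15 | 2-(2-bromoethyl)-1,3-dioxolane | BrCCC1OCCO1 | starting material
16 | 3-chloro-2-methylprop-1-ene | C=C(C)CCl | starting material
17 | [2-(1,3-dioxolan-2-yl)ethyl]magnesium bromide | Br[Mg]CCC1OCCO1 | intermediate
18 | 2-(4-methylpent-4-en-1-yl)-1,3-dioxolane | C=C(C)CCCC1OCCO1 | intermediate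
19 | 5-methylhex-5-enal | C=C(C)CCCC=O | intermediate
20 | (3R)-3-[(2R,3R)-5-hydroxy-2,3-dimethyl-6-methylidene-4,7-dioxo-3,4,6,7-tetrahydro-2H-chromen-8-yl]-3-phenylpropanoic acid (ortho-quinone methide) | C[C@H]1OC2=C([C@@H](c3ccccc3)CC(=O)O)C(=O)C(=C)C(O)=C2C(=O)[C@@H]1C | intermediate
21 | lactol acid (3R)-3-[(2R,3R,7R)-5,8-dihydroxy-2,3-dimethyl-7-(3-methylbut-3-en-1-yl)-4-oxo-3,4,7,8-tetrahydro-2H,6H-pyrano[3,2-g]chromen-10-yl]-3-phenylpropanoic acid (anomers) | C=C(C)CC[C@@H]1Cc2c(O)c3C(=O)[C@H](C)[C@@H](C)Oc3c([C@H](CC(=O)O)c3ccccc3)c2OC1O | intermediate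
22 | (3R)-3-[(2R,3R)-6-[(2R)-2-formyl-5-methylhex-5-en-1-yl]-5,7-dihydroxy-2,3-dimethyl-4-oxochroman-8-yl]-3-phenylpropanoic acid | C=C(C)CC[C@@H](C=O)Cc1c(O)c2C(=O)[C@H](C)[C@@H](C)Oc2c([C@H](CC(=O)O)c2ccccc2)c1O | intermediate
23 | (3R)-3-[(2R,3R)-5,7-dihydroxy-2,3-dimethyl-6-[(2R)-5-methyl-2-(2-methylprop-1-en-1-yl)hex-5-en-1-yl]-4-oxochroman-8-yl]-3-phenylpropanoic acid | C=C(C)CC[C@@H](C=C(C)C)Cc1c(O)c2C(=O)[C@H](C)[C@@H](C)Oc2c([C@H](CC(=O)O)c2ccccc2)c1O | intermediate
24 | 3-methylbut-2-en-1-yl acetate | CC(=O)OCC=C(C)C | starting material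
25 | CNP0155375.5 | C=C(C)CC[C@@H](C=C(C)C)C[C@@]1(CC=C(C)C)C(=O)C2=C(O)[C@H](C)[C@@H](C)OC2=C([C@H](CC(=O)O)c2ccccc2)C1=O | target

## Step count and risks

Total step count: 10. Longest linear sequence: 9 steps (steps 1–6 and 8–10); step 7 is a one-step side branch.

The three steps most likely to fail are steps 10, 8 and 2.

Step 10 is the riskiest: face selectivity on a free acid with three acidic sites is untested, and C8-attack or over-prenylation could compete. The fallback sets out from 23 and changes both the substrate and the source of asymmetry. Dehydrative lactonisation (1-ethyl-3-(3-dimethylaminopropyl)carbodiimide hydrochloride, 4-(dimethylamino)pyridine, CH2Cl2) ties the acid to 7-OH and gives the dihydrocoumarin lactone of 23 F1, in which only the 5-phenoxide can react. Alkylative dearomatisation of F1 with 1-bromo-3-methylbut-2-ene under chiral phase-transfer catalysis (N-(9-anthracenylmethyl)cinchonidinium or -cinchoninium bromide, whichever sets the quaternary (S) centre; CsOH·H2O, toluene, −40 °C) gives the C6-prenylated enol lactone F2. LiOH in THF–H2O at 0 °C opens the enol lactone and the route is rejoined at 25.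

Step 8 can fail if the quinone methide is consumed by side reactions faster than catalytic enamine turnover, or if the amine catalyst is sequestered. The fallback sets out from 19 and 14 and replaces catalysis by a stoichiometric auxiliary nucleophile. Aldehyde 19 is condensed with (R)-1-amino-2-(methoxymethyl)pyrrolidine to the hydrazone of 19 F3, which LiN(i-Pr)2 in THF converts into the lithium aza-enolate F4. F4 (4 equiv; the first equivalents deprotonate 14 and release 20) adds to 20 at −78 °C under auxiliary control to give the alkylated hydrazone F5. Two-phase aqueous oxalic acid removes the auxiliary and the route is rejoined at 21.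

Step 2 can fail by elimination of the activated β-hydroxy ester to the tiglate, and step 3 then has to rely on C3 epimerisation. The fallback sets out from 4 and forms the aryl ether by lactone opening instead. The cis-β-lactone (3R,4S)-3,4-dimethyloxetan-2-one F6 is made from propanoyl chloride and acetaldehyde by ketene–aldehyde cycloaddition (O-trimethylsilylquinine, LiClO4, i-Pr2NEt, −78 °C; the quinidine analogue if the antipode results). The caesium 4-phenoxide of 4 (Cs2CO3, DMF, 25 °C) opens F6 at C4 by SN2 alkyl–oxygen cleavage with inversion to give the free acid (2R,3R)-3-(4-formyl-3,5-dihydroxyphenoxy)-2-methylbutanoic acid F7, which already carries the trans configuration. Cyclisation of F7 in CF3SO3H rejoins the route at 8.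

## Further compounds

F1 | step 10 | lactone of 23 between the carboxyl group and 7-OH | C=C(C)CC[C@@H](C=C(C)C)Cc1c(O)c2C(=O)[C@H](C)[C@@H](C)Oc2c2c1OC(=O)C[C@@H]2c1ccccc1
F2 | step 10 | C6-prenylated enol lactone (lactone of 25) | C=C(C)CC[C@@H](C=C(C)C)C[C@@]1(CC=C(C)C)C(=O)C2=C(O[C@H](C)[C@@H](C)C2=O)C2=C1OC(=O)C[C@@H]2c1ccccc1
F3 | step 8 | (E)-N-[(2R)-2-(methoxymethyl)pyrrolidin-1-yl]-5-methylhex-5-en-1-imine | C=C(C)CCC/C=N/N1CCC[C@@H]1COC
F4 | step 8 | lithium aza-enolate of F3 | C=C(C)CC/C=C/N([Li])N1CCC[C@@H]1COC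
F5 | step 8 | hydrazone of 22 with (R)-1-amino-2-(methoxymethyl)pyrrolidine | C=C(C)CC[C@@H](/C=N/N1CCC[C@@H]1COC)Cc1c(O)c2C(=O)[C@H](C)[C@@H](C)Oc2c([C@H](CC(=O)O)c2ccccc2)c1O
F6 | step 2 | (3R,4S)-3,4-dimethyloxetan-2-one | C[C@@H]1OC(=O)[C@@H]1C
F7 | step 2 | (2R,3R)-3-(4-formyl-3,5-dihydroxyphenoxy)-2-methylbutanoic acid | C[C@@H](Oc1cc(O)c(C=O)c(O)c1)[C@@H](C)C(=O)O
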